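**Retrosynthetic overview**

- Ring B (the ketone ring of the tetralone) is opened at C1–C8a: an intramolecular Friedel–Crafts acylation of a 4,4-diarylbutanoic acid onto the hydroquinone ring A closes it late.
- The naphthalene is cut at C1′–C8a′ and C4′–C4a′. The plan rests on its substitution pattern: a free hydroxyl at C4′, para to the C1′–C4 bond in the same ring, and a methyl ether at C8′, peri to that bond in the other ring. A 2-substituted furan supplies C1′–C4′ and its oxygen becomes the C4′ hydroxyl; 3-methoxybenzyne supplies C4a′–C8a′ with the methoxy group already on C8′.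
- The C4 stereocentre is cut at its bond to ring A: rhodium/(S)-BINAP conjugate addition of a 2,5-bis(benzyloxy)phenylboronic acid to methyl 3-(2-furyl)acrylate, then Arndt–Eistert homologation.
- Order of ring formation: ring A and the furan are bought; the furan is annulated to the naphthalene (step 7); ring B is closed (step 10); debenzylation ends the route.

Key step: step 7

Remark: tetralone locants are C1–C8a, primed locants belong to the naphthalene. The target centre C4 is S; the R descriptor of the furan-bearing intermediates denotes the same spatial arrangement, because a 2-furyl group outranks the dialkoxyphenyl group whereas the naphthyl group does not.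

**Route**

Step 1
Reactants: 1 2-bromobenzene-1,4-diol
Product: 2 1,4-bis(benzyloxy)-2-bromobenzene
Conditions: BnBr (2.2 equiv), K2CO3, DMF, 60 °C, under N2
Reagents that add atoms: benzyl bromide, BrCc1ccccc1
Why: Williamson ether synthesis on both phenoxides, with the aryl bromide inert to carbonate and air excluded so that the hydroquinone is not oxidised before it is alkylated.

Step 2
Reactants: 2 1,4-bis(benzyloxy)-2-bromobenzene
Product: 5 [2,5-bis(benzyloxy)phenyl]boronic acid, via aryllithium 3 (not isolated), via lithium aryl(triisopropoxy)borate 4 (not isolated)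
Conditions: n-BuLi, THF, −78 °C; B(OiPr)3, −78 → 23 °C; then HCl (1 M aq.)
Reagents that add atoms: triisopropyl borate, CC(C)OB(OC(C)C)OC(C)C; water, O
Why: Bromine–lithium exchange at −78 °C should outrun benzylic deprotonation, and the aryllithium is trapped by the borate ester and hydrolysed to the boronic acid (lithiation–borylation).

Step 3
Reactants: 5 [2,5-bis(benzyloxy)phenyl]boronic acid; 6 methyl (2E)-3-(furan-2-yl)prop-2-enoate
Product: 7 methyl (3R)-3-[2,5-bis(benzyloxy)phenyl]-3-(furan-2-yl)propanoate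
Conditions: 5 (2 equiv), [RhCl(C2H4)2]2 (1.5 mol %), (S)-BINAP (3.3 mol %), KOH (10 mol %), dioxane/H2O 10:1, 50 °C
Reagents that add atoms: none
Why: Hayashi–Miyaura reaction, in which the aryl group passes from boron to monovalent rhodium and inserts the E-enoate; the (S)-BINAP complex is expected, by the accepted quadrant model for E-configured acyclic acceptors, to deliver the aryl group to the αsi face and so set the R centre, and water releases the product.

Step 4
Reactants: 7 methyl (3R)-3-[2,5-bis(benzyloxy)phenyl]-3-(furan-2-yl)propanoate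
Product: 8 (3R)-3-[2,5-bis(benzyloxy)phenyl]-3-(furan-2-yl)propanoic acid
Conditions: LiOH·H2O, THF/MeOH/H2O, 23 °C; then HCl (1 M aq.), 0 °C, to pH 3
Reagents that add atoms: lithium hydroxide, [Li+].[OH-]
Why: Ester saponification; the stereocentre is β to the carbonyl group and cannot epimerise, and the brief cold acidification spares the furan.

Step 5
Reactants: 8 (3R)-3-[2,5-bis(benzyloxy)phenyl]-3-(furan-2-yl)propanoic acid
Product: 10 (4R)-4-[2,5-bis(benzyloxy)phenyl]-1-diazo-4-(furan-2-yl)butan-2-one, via ethyl carbonic mixed anhydride 9 (not isolated)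
Conditions: ClCO2Et, Et3N, THF, −15 °C; then CH2N2, Et2O, 0 → 23 °C
Reagents that add atoms: diazomethane, C=[N+]=[N-]
Why: First stage of the Arndt–Eistert homologation, acylation of diazomethane by a mixed anhydride, chosen over the acid chloride so that no HCl meets the acid-sensitive furan.

Step 6
Reactants: 10 (4R)-4-[2,5-bis(benzyloxy)phenyl]-1-diazo-4-(furan-2-yl)butan-2-one
Product: 12 methyl (4R)-4-[2,5-bis(benzyloxy)phenyl]-4-(furan-2-yl)butanoate, via ketene 11 (not isolated)
Conditions: PhCO2Ag (10 mol %), Et3N, MeOH, 23 °C, in the dark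
Reagents that add atoms: methanol, CO
Why: Silver-catalysed Wolff rearrangement, in which the CH2 group migrates as N2 leaves and methanol traps the ketene as the homologous ester, the stereocentre taking no part.

Step 7
Reactants: 12 methyl (4R)-4-[2,5-bis(benzyloxy)phenyl]-4-(furan-2-yl)butanoate; 13 3-methoxy-2-(trimethylsilyl)phenyl trifluoromethanesulfonate
Product: 16 methyl (4S)-4-[2,5-bis(benzyloxy)phenyl]-4-(4-hydroxy-8-methoxynaphthalen-1-yl)butanoate, via 3-methoxybenzyne 14 (not isolated), via oxygen-bridged cycloadduct 15 (not isolated)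
Conditions: 13 (2 equiv), CsF (4 equiv), MeCN, 23 °C; then HCl (conc. aq., cat.), MeOH, 23 °C
Reagents that add atoms: none
Why: Fluoride attacks the silicon of 13 and triflate leaves, releasing 3-methoxybenzyne 14, which adds across C2 and C5 of the furan in a concerted but asynchronous [4+2] cycloaddition (aryne–furan Diels–Alder reaction) to give the 7-oxabenzonorbornadiene 15. This intermolecular cycloaddition forms C4′–C4a′ and C1′–C8a′ and so closes the carbocyclic ring C1′–C4′/C4a′/C8a′ of the naphthalene in one event, with the furan oxygen spanning C1′ and C4′ as a bridge. The step needs the orientation that sets the substituted furan carbon next to the methoxy-bearing side of the aryne: the inductive pull of the methoxy group distorts the aryne so that the carbon meta to it is the electrophilic end, which should bond first to the unsubstituted, more nucleophilic furan α-carbon, while the second bond at the crowded end is still long in the transition state and the clash between the branched side chain and the methoxy group is thereby lessened. Acid then ionises the bridge C–O bond at C1′, where the cation is tertiary, allylic and benzylic and is stabilised by the ortho methoxy group, and loss of the C4′ proton aromatises the ring to the 4-alkyl-1-naphthol with the oxygen left on C4′ (acid-catalysed isomerisation of 1,4-epoxy-1,4-dihydronaphthalenes to 1-naphthols). The two bridgehead centres of 15 form without control and are destroyed on aromatisation, so no new stereocentre remains, and the C4 centre carries no bond that fluoride or dilute acid can break and is carried through unchanged. The ester is kept because a free acid would add to the aryne, and the acid is introduced only after the aryne is spent so that the new naphthol cannot be O-arylated.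

Step 8
Reactants: 16 methyl (4S)-4-[2,5-bis(benzyloxy)phenyl]-4-(4-hydroxy-8-methoxynaphthalen-1-yl)butanoate
Product: 17 methyl (4S)-4-[4-(benzyloxy)-8-methoxynaphthalen-1-yl]-4-[2,5-bis(benzyloxy)phenyl]butanoate
Conditions: BnBr, K2CO3, DMF, 23 °C, under N2
Reagents that add atoms: benzyl bromide, BrCc1ccccc1
Why: Williamson benzylation of the naphthol, which protects the oxidation-prone 4-alkyl-1-naphthol and keeps the hydroxyl from being acylated in step 10.

Step 9
Reactants: 17 methyl (4S)-4-[4-(benzyloxy)-8-methoxynaphthalen-1-yl]-4-[2,5-bis(benzyloxy)phenyl]butanoate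
Product: 18 (4S)-4-[4-(benzyloxy)-8-methoxynaphthalen-1-yl]-4-[2,5-bis(benzyloxy)phenyl]butanoic acid
Conditions: LiOH·H2O, THF/MeOH/H2O, 23 °C; then HCl (1 M aq.)
Reagents that add atoms: lithium hydroxide, [Li+].[OH-]
Why: Ester saponification under conditions that leave aryl ethers and the diarylmethine centre, which is not acidic enough for hydroxide, untouched.

Step 10
Reactants: 18 (4S)-4-[4-(benzyloxy)-8-methoxynaphthalen-1-yl]-4-[2,5-bis(benzyloxy)phenyl]butanoic acid
Product: 20 (4S)-5,8-bis(benzyloxy)-4-[4-(benzyloxy)-8-methoxynaphthalen-1-yl]-3,4-dihydronaphthalen-1(2H)-one, via mixed trifluoroacetic anhydride 19 (not isolated)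
Conditions: TFAA (3 equiv), CH2Cl2, 0 → 23 °C
Reagents that add atoms: none
Why: Intramolecular Friedel–Crafts acylation through the mixed anhydride closes ring B as a six-membered ring at the ring A carbon ortho to a benzyloxy group, whereas the competing site C2′ of the naphthalene is meta to its benzyloxy group, and the absence of a metal Lewis acid spares the benzyl ethers.

Step 11
Reactants: 20 (4S)-5,8-bis(benzyloxy)-4-[4-(benzyloxy)-8-methoxynaphthalen-1-yl]-3,4-dihydronaphthalen-1(2H)-one
Product: 21 (4S)-5,8-dihydroxy-4-(4-hydroxy-8-methoxynaphthalen-1-yl)-3,4-dihydronaphthalen-1(2H)-one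
Conditions: H2 (1 atm), 10% Pd/C, EtOAc/EtOH, 23 °C, work-up under inert gas
Reagents that add atoms: none
Why: Hydrogenolysis of the three benzyl ethers, with the methyl ether inert and the electron-rich aryl ketone and diarylmethine C–H not expected to be reduced at ambient pressure and temperature.

**Compound list**

1 | 2-bromobenzene-1,4-diol | Oc1ccc(O)c(Br)c1 | starting material
2 | 1,4-bis(benzyloxy)-2-bromobenzene | Brc1cc(OCc2ccccc2)ccc1OCc1ccccc1 | intermediate
3 | [2,5-bis(benzyloxy)phenyl]lithium | [Li]c1cc(OCc2ccccc2)ccc1OCc1ccccc1 | intermediate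
4 | lithium [2,5-bis(benzyloxy)phenyl]tri(propan-2-yloxy)borate | [Li+].CC(C)O[B-](OC(C)C)(OC(C)C)c1cc(OCc2ccccc2)ccc1OCc1ccccc1 | intermediate
5 | [2,5-bis(benzyloxy)phenyl]boronic acid | OB(O)c1cc(OCc2ccccc2)ccc1OCc1ccccc1 | intermediate
6 | methyl (2E)-3-(furan-2-yl)prop-2-enoate | COC(=O)/C=C/c1ccco1 | starting material
7 | methyl (3R)-3-[2,5-bis(benzyloxy)phenyl]-3-(furan-2-yl)propanoate | o1cccc1[C@@H](c1cc(OCc2ccccc2)ccc1OCc1ccccc1)CC(=O)OC | intermediate
8 | (3R)-3-[2,5-bis(benzyloxy)phenyl]-3-(furan-2-yl)propanoic acid | o1cccc1[C@@H](c1cc(OCc2ccccc2)ccc1OCc1ccccc1)CC(=O)O | intermediate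
9 | (3R)-3-[2,5-bis(benzyloxy)phenyl]-3-(furan-2-yl)propanoic ethyl carbonic anhydride | o1cccc1[C@@H](c1cc(OCc2ccccc2)ccc1OCc1ccccc1)CC(=O)OC(=O)OCC | intermediate
10 | (4R)-4-[2,5-bis(benzyloxy)phenyl]-1-diazo-4-(furan-2-yl)butan-2-one | o1cccc1[C@@H](c1cc(OCc2ccccc2)ccc1OCc1ccccc1)CC(=O)C=[N+]=[N-] | intermediate
11 | (4R)-4-[2,5-bis(benzyloxy)phenyl]-4-(furan-2-yl)but-1-en-1-one (ketene) | o1cccc1[C@@H](c1cc(OCc2ccccc2)ccc1OCc1ccccc1)CC=C=O | intermediate
12 | methyl (4R)-4-[2,5-bis(benzyloxy)phenyl]-4-(furan-2-yl)butanoate | o1cccc1[C@@H](c1cc(OCc2ccccc2)ccc1OCc1ccccc1)CCC(=O)OC | intermediate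
13 | 3-methoxy-2-(trimethylsilyl)phenyl trifluoromethanesulfonate | COc1cccc(OS(=O)(=O)C(F)(F)F)c1[Si](C)(C)C | starting material
14 | 3-methoxybenzyne (1-methoxycyclohexa-1,3-dien-5-yne) | COC1=CC=CC#C1 | intermediate
15 | methyl (4R)-4-[2,5-bis(benzyloxy)phenyl]-4-(8-methoxy-1,4-dihydro-1,4-epoxynaphthalen-1-yl)butanoate, both bridgehead diastereomers | COc1cccc2c1C1(OC2C=C1)[C@@H](c1cc(OCc2ccccc2)ccc1OCc1ccccc1)CCC(=O)OC | intermediate
16 | methyl (4S)-4-[2,5-bis(benzyloxy)phenyl]-4-(4-hydroxy-8-methoxynaphthalen-1-yl)butanoate | COc1cccc2c(O)ccc([C@@H](c3cc(OCc4ccccc4)ccc3OCc3ccccc3)CCC(=O)OC)c12 | intermediate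
17 | methyl (4S)-4-[4-(benzyloxy)-8-methoxynaphthalen-1-yl]-4-[2,5-bis(benzyloxy)phenyl]butanoate | COc1cccc2c(OCc3ccccc3)ccc([C@@H](c3cc(OCc4ccccc4)ccc3OCc3ccccc3)CCC(=O)OC)c12 | intermediate
18 | (4S)-4-[4-(benzyloxy)-8-methoxynaphthalen-1-yl]-4-[2,5-bis(benzyloxy)phenyl]butanoic acid | COc1cccc2c(OCc3ccccc3)ccc([C@@H](c3cc(OCc4ccccc4)ccc3OCc3ccccc3)CCC(=O)O)c12 | intermediate
19 | (4S)-4-[4-(benzyloxy)-8-methoxynaphthalen-1-yl]-4-[2,5-bis(benzyloxy)phenyl]butanoic trifluoroacetic anhydride | COc1cccc2c(OCc3ccccc3)ccc([C@@H](c3cc(OCc4ccccc4)ccc3OCc3ccccc3)CCC(=O)OC(=O)C(F)(F)F)c12 | intermediate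
20 | (4S)-5,8-bis(benzyloxy)-4-[4-(benzyloxy)-8-methoxynaphthalen-1-yl]-3,4-dihydronaphthalen-1(2H)-one | COc1cccc2c(OCc3ccccc3)ccc([C@@H]3CCC(=O)c4c(OCc5ccccc5)ccc(OCc5ccccc5)c43)c12 | intermediate
21 | (4S)-5,8-dihydroxy-4-(4-hydroxy-8-methoxynaphthalen-1-yl)-3,4-dihydronaphthalen-1(2H)-one | COc1cccc2c(O)ccc([C@@H]3CCC(=O)c4c(O)ccc(O)c43)c12 | target

**Totals**

Total steps: 11. Longest linear sequence: 11 steps (1 to 21).

**Steps most likely to fail**

Step 7. The cycloaddition may take the opposite orientation: the branched substituent at the furan α-carbon turns away from the methoxy group of the aryne, and the methoxy group ends peri to the hydroxyl instead of peri to the side chain. The fallback sets out from boronic acid 5 and comes back at ester 17. It fixes the naphthalene substitution by electrophilic bromination before the stereocentre exists.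
- Naphthalene-1,5-diol is monobenzylated (BnBr 1 equiv, K2CO3, acetone) to 5-(benzyloxy)naphthalen-1-ol F1 and acetylated (Ac2O, pyridine) to 5-(benzyloxy)naphthalen-1-yl acetate F2.
- Because the acetoxy group is the weaker donor, NBS in MeCN should brominate para to the benzyl ether and give 5-(benzyloxy)-8-bromonaphthalen-1-yl acetate F3.
- K2CO3 in MeOH frees 5-(benzyloxy)-8-bromonaphthalen-1-ol F4, which is methylated in the same flask with MeI to 4-(benzyloxy)-1-bromo-8-methoxynaphthalene F5.
- A Heck reaction with methyl acrylate (Pd(OAc)2, P(o-tol)3, Et3N, DMF, 100 °C) gives methyl (2E)-3-[4-(benzyloxy)-8-methoxynaphthalen-1-yl]prop-2-enoate F6.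
- Conjugate addition of 5 under the conditions of step 3, again with (S)-BINAP and on the same αsi face, should give methyl (3S)-3-[4-(benzyloxy)-8-methoxynaphthalen-1-yl]-3-[2,5-bis(benzyloxy)phenyl]propanoate F7.
- Homologation as in steps 4 to 6 passes through (3S)-3-[4-(benzyloxy)-8-methoxynaphthalen-1-yl]-3-[2,5-bis(benzyloxy)phenyl]propanoic acid F8, its ethyl carbonic mixed anhydride F9, (4S)-4-[4-(benzyloxy)-8-methoxynaphthalen-1-yl]-4-[2,5-bis(benzyloxy)phenyl]-1-diazobutan-2-one F10 and the ketene (4S)-4-[4-(benzyloxy)-8-methoxynaphthalen-1-yl]-4-[2,5-bis(benzyloxy)phenyl]but-1-en-1-one F11; methanol trapping gives 17.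

Step 3. Insertion of the β-furyl enoate into the ortho-substituted arylrhodium may be slow, so that protodeboronation consumes the boronic acid and incomplete face selection lowers the enantiomeric purity. The fallback sets out from bromide 2 and comes back at acid 8. It replaces catalyst control by a chiral auxiliary.
- (4S)-4-Phenyl-1,3-oxazolidin-2-one is N-acylated with (2E)-3-(furan-2-yl)prop-2-enoyl chloride (Et3N, LiCl, THF) to (4S)-3-[(2E)-3-(furan-2-yl)prop-2-enoyl]-4-phenyl-1,3-oxazolidin-2-one F12.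
- Bromide 2 is converted with Mg in THF into [2,5-bis(benzyloxy)phenyl]magnesium bromide F13.
- With CuBr·SMe2 at −40 °C, F13 should add to the magnesium-chelated s-cis imide on the face away from the phenyl group and give (4S)-3-[(3R)-3-[2,5-bis(benzyloxy)phenyl]-3-(furan-2-yl)propanoyl]-4-phenyl-1,3-oxazolidin-2-one F14.
- LiOH/H2O2 in THF/H2O at 0 °C removes the auxiliary and returns acid 8; the diastereomers of F14 can be separated beforehand.

Step 10. The acylation may be diverted to C2′ of the electron-rich benzyloxynaphthalene, or the acidic medium may strip or shift a benzyl group. The fallback sets out from naphthol 16 and comes back at target 21. It leaves out the benzylation of step 8 and uses a transient electron-poor ester on the naphthol to shut that ring off.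
- Saponification of 16 (LiOH, degassed THF/H2O) gives (4S)-4-[2,5-bis(benzyloxy)phenyl]-4-(4-hydroxy-8-methoxynaphthalen-1-yl)butanoic acid F15.
- Excess TFAA in CH2Cl2 at 0 °C converts F15 into the naphthyl trifluoroacetate that is also the mixed trifluoroacetic anhydride of the acid F16, whose naphthalene ring is deactivated.
- Ring closure onto ring A then gives 4-[(1S)-5,8-bis(benzyloxy)-4-oxo-1,2,3,4-tetrahydronaphthalen-1-yl]-5-methoxynaphthalen-1-yl trifluoroacetate F17.
- Work-up with NaHCO3 in MeOH cleaves the labile aryl trifluoroacetate to (4S)-5,8-bis(benzyloxy)-4-(4-hydroxy-8-methoxynaphthalen-1-yl)-3,4-dihydronaphthalen-1(2H)-one F18.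
- Hydrogenolysis as in step 11 gives 21.

**Further compounds**

F1 | step 7 | 5-(benzyloxy)naphthalen-1-ol | Oc1cccc2c(OCc3ccccc3)cccc12
F2 | step 7 | 5-(benzyloxy)naphthalen-1-yl acetate | CC(=O)Oc1cccc2c(OCc3ccccc3)cccc12
F3 | step 7 | 5-(benzyloxy)-8-bromonaphthalen-1-yl acetate | CC(=O)Oc1cccc2c(OCc3ccccc3)ccc(Br)c12
F4 | step 7 | 5-(benzyloxy)-8-bromonaphthalen-1-ol | Oc1cccc2c(OCc3ccccc3)ccc(Br)c12
F5 | step 7 | 4-(benzyloxy)-1-bromo-8-methoxynaphthalene | COc1cccc2c(OCc3ccccc3)ccc(Br)c12
F6 | step 7 | methyl (2E)-3-[4-(benzyloxy)-8-methoxynaphthalen-1-yl]prop-2-enoate | COc1cccc2c(OCc3ccccc3)ccc(/C=C/C(=O)OC)c12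
F7 | step 7 | methyl (3S)-3-[4-(benzyloxy)-8-methoxynaphthalen-1-yl]-3-[2,5-bis(benzyloxy)phenyl]propanoate | COc1cccc2c(OCc3ccccc3)ccc([C@@H](c3cc(OCc4ccccc4)ccc3OCc3ccccc3)CC(=O)OC)c12
F8 | step 7 | (3S)-3-[4-(benzyloxy)-8-methoxynaphthalen-1-yl]-3-[2,5-bis(benzyloxy)phenyl]propanoic acid | COc1cccc2c(OCc3ccccc3)ccc([C@@H](c3cc(OCc4ccccc4)ccc3OCc3ccccc3)CC(=O)O)c12
F9 | step 7 | (3S)-3-[4-(benzyloxy)-8-methoxynaphthalen-1-yl]-3-[2,5-bis(benzyloxy)phenyl]propanoic ethyl carbonic anhydride | COc1cccc2c(OCc3ccccc3)ccc([C@@H](c3cc(OCc4ccccc4)ccc3OCc3ccccc3)CC(=O)OC(=O)OCC)c12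
F10 | step 7 | (4S)-4-[4-(benzyloxy)-8-methoxynaphthalen-1-yl]-4-[2,5-bis(benzyloxy)phenyl]-1-diazobutan-2-one | COc1cccc2c(OCc3ccccc3)ccc([C@@H](c3cc(OCc4ccccc4)ccc3OCc3ccccc3)CC(=O)C=[N+]=[N-])c12
F11 | step 7 | (4S)-4-[4-(benzyloxy)-8-methoxynaphthalen-1-yl]-4-[2,5-bis(benzyloxy)phenyl]but-1-en-1-one | COc1cccc2c(OCc3ccccc3)ccc([C@@H](c3cc(OCc4ccccc4)ccc3OCc3ccccc3)CC=C=O)c12
F12 | step 3 | (4S)-3-[(2E)-3-(furan-2-yl)prop-2-enoyl]-4-phenyl-1,3-oxazolidin-2-one | O=C1OC[C@H](c2ccccc2)N1C(=O)/C=C/c1ccco1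
F13 | step 3 | [2,5-bis(benzyloxy)phenyl]magnesium bromide | Br[Mg]c1cc(OCc2ccccc2)ccc1OCc1ccccc1
F14 | step 3 | (4S)-3-[(3R)-3-[2,5-bis(benzyloxy)phenyl]-3-(furan-2-yl)propanoyl]-4-phenyl-1,3-oxazolidin-2-one | O=C1OC[C@H](c2ccccc2)N1C(=O)C[C@@H](c1ccco1)c1cc(OCc2ccccc2)ccc1OCc1ccccc1
F15 | step 10 | (4S)-4-[2,5-bis(benzyloxy)phenyl]-4-(4-hydroxy-8-methoxynaphthalen-1-yl)butanoic acid | COc1cccc2c(O)ccc([C@@H](c3cc(OCc4ccccc4)ccc3OCc3ccccc3)CCC(=O)O)c12
F16 | step 10 | (4S)-4-[2,5-bis(benzyloxy)phenyl]-4-[8-methoxy-4-(trifluoroacetyloxy)naphthalen-1-yl]butanoic trifluoroacetic anhydride | COc1cccc2c(OC(=O)C(F)(F)F)ccc([C@@H](c3cc(OCc4ccccc4)ccc3OCc3ccccc3)CCC(=O)OC(=O)C(F)(F)F)c12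
F17 | step 10 | 4-[(1S)-5,8-bis(benzyloxy)-4-oxo-1,2,3,4-tetrahydronaphthalen-1-yl]-5-methoxynaphthalen-1-yl trifluoroacetate | COc1cccc2c(OC(=O)C(F)(F)F)ccc([C@@H]3CCC(=O)c4c(OCc5ccccc5)ccc(OCc5ccccc5)c43)c12
F18 | step 10 | (4S)-5,8-bis(benzyloxy)-4-(4-hydroxy-8-methoxynaphthalen-1-yl)-3,4-dihydronaphthalen-1(2H)-one | COc1cccc2c(O)ccc([C@@H]3CCC(=O)c4c(OCc5ccccc5)ccc(OCc5ccccc5)c43)c12
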